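Locants in the text are those of the hydroazulene core of the target: C3 carbinol carbon, C3a ring-fusion CH, C4 ester carbon, C6 methyl-bearing alkene carbon, C8 ketone, C8a quaternary carbon.
Retrosynthesis cuts, in order: the ester O–acyl bond; C8=O (allylic C–H oxidation); C4–H (ketone reduction); C3–C3a (ring closure); C3–isopropyl; C8a–C1 (conjugate addition); then one carbon (C3a) out of the seven-membered ring, back to 2,5-dimethylphenol.
Forward: the benzene ring becomes a cyclohexa-1,4-diene, then a siloxycyclopropane, then the seven-membered dienone; the side chain is added and turned into an isopropyl ketone; the five-membered ring is closed by joining C3 to C3a; reduction, acylation and oxidation finish.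
Enabling feature: O–C3 and O–C4 are 1,3 across C3a (an aldol pattern once C4 is a ketone) and C3 is tied to C3a through C2, C1 and C8a, so a ketyl at C3 reaches C3a of a ring enol triflate (C3a=C4–OTf) in a 5-exo closure; the triflyl group, the only helper, is expelled in the same step as C4 becomes the ketone.
Stereochemistry: C8a from the catalyst-controlled conjugate addition; C3a (cis fusion) and C3 (OH trans to C4) from the key step under control of C8a; C4 from hydride addition to the convex face of the bicyclic ketone.

Key step: step 9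

Remark: 6 and 7 are racemic and 16 is a mixture of carbinol epimers; these centres are erased in steps 4 and 8, so they are drawn with relative or without configuration.

Step 1
Reactants: 1 2,5-dimethylphenol; 2 tert-butyldimethylsilyl chloride
Product: 3 tert-butyl(2,5-dimethylphenoxy)dimethylsilane
Conditions: imidazole, DMF, rt
Reagents that add atoms: tert-butyldimethylsilyl chloride CC(C)(C)[Si](C)(C)Cl
Why: O-silylation of the phenol gives a bulky aryl silyl ether that should withstand dissolving-metal reduction and later supplies the silyl leaving group of the ring enlargement.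

Step 2
Reactants: 3 tert-butyl(2,5-dimethylphenoxy)dimethylsilane
Product: 4 tert-butyl[(2,5-dimethylcyclohexa-1,4-dien-1-yl)oxy]dimethylsilane
Conditions: Li, NH3(l), THF, t-BuOH, −78 °C
Reagents that add atoms: none
Why: Birch reduction of an aryl ether leaves the oxygen-bearing and both methyl-bearing carbons on the two isolated double bonds, which fixes the 1,4-diene with the silyl enol ether between C1 and C2.

Step 3
Reactants: 4 tert-butyl[(2,5-dimethylcyclohexa-1,4-dien-1-yl)oxy]dimethylsilane; 5 diiodomethane
Product: 6 racemic tert-butyl[(3,6-dimethylbicyclo[4.1.0]hept-3-en-1-yl)oxy]dimethylsilane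
Conditions: Zn–Cu couple, Et2O, reflux
Reagents that add atoms: diiodomethane ICI
Why: Simmons–Smith cyclopropanation, in which the electrophilic zinc carbenoid should attack the electron-rich silyl enol ether much faster than the trisubstituted alkene; the cis fusion is the only one possible.

Step 4
Reactants: 6 racemic tert-butyl[(3,6-dimethylbicyclo[4.1.0]hept-3-en-1-yl)oxy]dimethylsilane
Product: 8 3,6-dimethylcyclohepta-2,5-dien-1-one, via chloro ketone 7 (not isolated)
Conditions: FeCl3 (2.2 equiv), DMF, 0 °C; then NaOAc, MeOH, rt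
Reagents that add atoms: none
Why: Oxidative ring enlargement of a siloxycyclopropane, in which one-electron oxidation by FeCl3 cleaves the internal cyclopropane bond to the tertiary β-keto radical, chlorine transfer gives the β-chloro ketone and mild base removes HCl by an E1cB path into conjugation without moving the skipped second double bond.

Step 5
Reactants: 8 3,6-dimethylcyclohepta-2,5-dien-1-one; 9 [2-(1,3-dioxolan-2-yl)ethyl]magnesium bromide; 10 N-(5-chloropyridin-2-yl)-1,1,1-trifluoro-N-(trifluoromethylsulfonyl)methanesulfonamide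
Product: 12 (3R)-3-[2-(1,3-dioxolan-2-yl)ethyl]-3,6-dimethylcyclohepta-1,5-dien-1-yl trifluoromethanesulfonate, via magnesium enolate 11 (not isolated)
Conditions: Cu(OTf)2 (5 mol %), chiral imidazolinium salt as carbene ligand precursor (the enantiomer that gives the 3R product), Et2O, −30 °C; then 10, DMPU, −30 °C to rt
Reagents that add atoms: [2-(1,3-dioxolan-2-yl)ethyl]magnesium bromide Br[Mg]CCC1OCCO1; N-(5-chloropyridin-2-yl)-1,1,1-trifluoro-N-(trifluoromethylsulfonyl)methanesulfonamide Clc1ccc(N(S(=O)(=O)C(F)(F)F)S(=O)(=O)C(F)(F)F)nc1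
Why: Copper-catalysed asymmetric conjugate addition of a Grignard reagent to the β-methyl cycloalkenone should set the quaternary centre (future C8a) by catalyst control, and O-triflation of the magnesium enolate fixes the enol double bond regiospecifically toward that centre (future C3a=C4).

Step 6
Reactants: 12 (3R)-3-[2-(1,3-dioxolan-2-yl)ethyl]-3,6-dimethylcyclohepta-1,5-dien-1-yl trifluoromethanesulfonate; 13 water
Product: 14 (3R)-3,6-dimethyl-3-(3-oxopropyl)cyclohepta-1,5-dien-1-yl trifluoromethanesulfonate
Conditions: 1 M HCl, THF, rt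
Reagents that add atoms: water O
Why: Acid-catalysed acetal hydrolysis frees the aldehyde, while the enol triflate is stable to aqueous acid and the stereocentre is untouched.

Step 7
Reactants: 14 (3R)-3,6-dimethyl-3-(3-oxopropyl)cyclohepta-1,5-dien-1-yl trifluoromethanesulfonate; 15 isopropylmagnesium chloride
Product: 16 (3R)-3-(3-hydroxy-4-methylpentyl)-3,6-dimethylcyclohepta-1,5-dien-1-yl trifluoromethanesulfonate (both carbinol epimers)
Conditions: THF, −78 °C; aq. NH4Cl
Reagents that add atoms: isopropylmagnesium chloride CC(C)[Mg]Cl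
Why: Grignard addition to the aldehyde brings in the isopropyl group; alkenyl triflates do not react with Grignard reagents without a transition-metal catalyst, and the new carbinol centre is oxidised in the next step.

Step 8
Reactants: 16 (3R)-3-(3-hydroxy-4-methylpentyl)-3,6-dimethylcyclohepta-1,5-dien-1-yl trifluoromethanesulfonate
Product: 17 (3R)-3,6-dimethyl-3-(4-methyl-3-oxopentyl)cyclohepta-1,5-dien-1-yl trifluoromethanesulfonate
Conditions: Dess–Martin periodinane, CH2Cl2, rt
Reagents that add atoms: none
Why: Dess–Martin oxidation of the secondary alcohol under near-neutral conditions gives the isopropyl ketone needed as ketyl precursor and should leave the enol triflate and both alkenes intact.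

Step 9
Reactants: 17 (3R)-3,6-dimethyl-3-(4-methyl-3-oxopentyl)cyclohepta-1,5-dien-1-yl trifluoromethanesulfonate
Product: 18 (3R,3aS,8aR)-3-hydroxy-6,8a-dimethyl-3-(propan-2-yl)-2,3,3a,5,8,8a-hexahydroazulen-4(1H)-one (cis-fused, 3-OH trans to C4)
Conditions: SmI2 (2.2 equiv), HMPA, THF, −78 to −20 °C; pH 7 buffer
Reagents that add atoms: none
Why: Proposed new method: SmI2/HMPA reduces the isopropyl ketone to a samarium ketyl whose carbon (future C3) adds 5-exo-trig to the unsubstituted carbon of the ring enol triflate (future C3a), and the α-triflyloxy radical thus formed at C4 breaks its O–S bond to give the C4 ketone and CF3SO2•, which a second SmI2 reduces to triflinate, so that the net result is an aldol-type union in which the carbonyl carbon reacts as a nucleophilic radical and the enol carbon as the acceptor. The closest known reaction types are the SmI2-promoted ketyl–olefin cyclization and the addition–fragmentation of carbon radicals on alkenyl triflates that gives α-substituted ketones; their combination with a ketyl radical has not been shown. The cyclopentane ring is closed in the 5-exo-trig mode onto the preformed seven-membered ring. C3a is set by the tether, since the three-atom chain on C8a can reach only its own face of the seven-membered ring, which gives the cis fusion; C3 is set by the anti arrangement of the bulky samarium-bound ketyl oxygen and the acceptor double bond in the chair-like transition state, the usual preference of ketyl–olefin closures, which places the hydroxyl trans to C4 and the isopropyl group cis, the diastereomer that a chelated enolate aldol would not be expected to give. The step needs reduction of the ketone in preference to the triflate, 5-exo attack at C3a in preference to 6-exo attack at C7 of the trisubstituted alkene, and survival of the β-hydroxy ketone; HMPA-accelerated ketyl formation, the electron-poor triflyloxy alkene with the smaller ring being formed, and the use of only two equivalents of SmI2 with a cold buffered quench should secure them.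

Step 10
Reactants: 18 (3R,3aS,8aR)-3-hydroxy-6,8a-dimethyl-3-(propan-2-yl)-2,3,3a,5,8,8a-hexahydroazulen-4(1H)-one
Product: 19 (3R,3aR,4S,8aR)-6,8a-dimethyl-3-(propan-2-yl)-1,2,3,3a,4,5,8,8a-octahydroazulene-3,4-diol
Conditions: Me4NBH(OAc)3, MeCN–AcOH, −30 °C
Reagents that add atoms: none
Why: Hydroxyl-directed reduction of a β-hydroxy ketone with triacetoxyborohydride (Evans–Saksena reduction), in a weakly acidic medium that avoids retro-aldol cleavage, should deliver hydride to C4 on the convex face of the cis-fused bicycle (the face of H3a and the C3 hydroxyl, away from the C3 isopropyl group) and so give the 4S alcohol with its oxygen cis to C3.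

Step 11
Reactants: 19 (3R,3aR,4S,8aR)-6,8a-dimethyl-3-(propan-2-yl)-1,2,3,3a,4,5,8,8a-octahydroazulene-3,4-diol; 20 4-methoxybenzoyl chloride
Product: 21 (3R,3aR,4S,8aR)-3-hydroxy-6,8a-dimethyl-3-(propan-2-yl)-1,2,3,3a,4,5,8,8a-octahydroazulen-4-yl 4-methoxybenzoate
Conditions: pyridine, DMAP (cat.), CH2Cl2, 0 °C to rt
Reagents that add atoms: 4-methoxybenzoyl chloride COc1ccc(C(Cl)=O)cc1
Why: Acylation with an acid chloride under nucleophilic catalysis should occur only at the secondary C4 hydroxyl, the tertiary C3 hydroxyl being too hindered.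

Step 12
Reactants: 21 (3R,3aR,4S,8aR)-3-hydroxy-6,8a-dimethyl-3-(propan-2-yl)-1,2,3,3a,4,5,8,8a-octahydroazulen-4-yl 4-methoxybenzoate; 22 tert-butyl hydroperoxide
Product: 23 (3R,3aR,4S,8aS)-3-hydroxy-6,8a-dimethyl-8-oxo-3-(propan-2-yl)-1,2,3,3a,4,5,8,8a-octahydroazulen-4-yl 4-methoxybenzoate (target)
Conditions: Rh2(cap)4 (1 mol %, cap = caprolactamate), aq. t-BuOOH, ClCH2CH2Cl, 40 °C, no base
Reagents that add atoms: tert-butyl hydroperoxide CC(C)(C)OO
Why: Dirhodium-catalysed allylic C–H oxidation should turn the methylene next to the unsubstituted alkene carbon (C8, between C7 and C8a) into the enone carbonyl, as 1-methylcycloalkenes give 3-methylcycloalk-2-enones, while the C5 methylene is deactivated by the acyloxy-bearing C4 and base-free conditions avoid loss of the carboxylate from the product.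

Compound list
1 | 2,5-dimethylphenol | Cc1ccc(C)c(O)c1 | starting material
2 | tert-butyldimethylsilyl chloride | CC(C)(C)[Si](C)(C)Cl | starting material
3 | tert-butyl(2,5-dimethylphenoxy)dimethylsilane | Cc1ccc(C)c(O[Si](C)(C)C(C)(C)C)c1 | intermediate
4 | tert-butyl[(2,5-dimethylcyclohexa-1,4-dien-1-yl)oxy]dimethylsilane | CC1=C(O[Si](C)(C)C(C)(C)C)CC(C)=CC1 | intermediate
5 | diiodomethane | ICI | starting material
6 | racemic tert-butyl[(3,6-dimethylbicyclo[4.1.0]hept-3-en-1-yl)oxy]dimethylsilane, cis-fused, one enantiomer drawn | C[C@]12C[C@@]1(O[Si](C)(C)C(C)(C)C)CC(C)=CC2 | intermediate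
7 | racemic 3-chloro-3,6-dimethylcyclohept-5-en-1-one (not isolated) | O=C1CC(C)(Cl)CC=C(C)C1 | intermediate
8 | 3,6-dimethylcyclohepta-2,5-dien-1-one | O=C1C=C(C)CC=C(C)C1 | intermediate
9 | [2-(1,3-dioxolan-2-yl)ethyl]magnesium bromide | Br[Mg]CCC1OCCO1 | starting material
10 | N-(5-chloropyridin-2-yl)-1,1,1-trifluoro-N-(trifluoromethylsulfonyl)methanesulfonamide | Clc1ccc(N(S(=O)(=O)C(F)(F)F)S(=O)(=O)C(F)(F)F)nc1 | starting material
11 | bromomagnesium (3R)-3-[2-(1,3-dioxolan-2-yl)ethyl]-3,6-dimethylcyclohepta-1,5-dien-1-olate (not isolated) | Br[Mg]OC1=C[C@](C)(CCC2OCCO2)CC=C(C)C1 | intermediate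
12 | (3R)-3-[2-(1,3-dioxolan-2-yl)ethyl]-3,6-dimethylcyclohepta-1,5-dien-1-yl trifluoromethanesulfonate | O1CCOC1CC[C@]2(C)CC=C(C)CC(OS(=O)(=O)C(F)(F)F)=C2 | intermediate
13 | water | O | starting material
14 | (3R)-3,6-dimethyl-3-(3-oxopropyl)cyclohepta-1,5-dien-1-yl trifluoromethanesulfonate | O=CCC[C@]1(C)CC=C(C)CC(OS(=O)(=O)C(F)(F)F)=C1 | intermediate
15 | isopropylmagnesium chloride | CC(C)[Mg]Cl | starting material
16 | (3R)-3-(3-hydroxy-4-methylpentyl)-3,6-dimethylcyclohepta-1,5-dien-1-yl trifluoromethanesulfonate, carbinol epimers | CC(C)C(O)CC[C@]1(C)CC=C(C)CC(OS(=O)(=O)C(F)(F)F)=C1 | intermediate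
17 | (3R)-3,6-dimethyl-3-(4-methyl-3-oxopentyl)cyclohepta-1,5-dien-1-yl trifluoromethanesulfonate | CC(C)C(=O)CC[C@]1(C)CC=C(C)CC(OS(=O)(=O)C(F)(F)F)=C1 | intermediate
18 | (3R,3aS,8aR)-3-hydroxy-6,8a-dimethyl-3-(propan-2-yl)-2,3,3a,5,8,8a-hexahydroazulen-4(1H)-one | O=C1CC(C)=CC[C@@]2(C)CC[C@@](O)(C(C)C)[C@@H]12 | intermediate
19 | (3R,3aR,4S,8aR)-6,8a-dimethyl-3-(propan-2-yl)-1,2,3,3a,4,5,8,8a-octahydroazulene-3,4-diol | O[C@H]1CC(C)=CC[C@@]2(C)CC[C@@](O)(C(C)C)[C@@H]12 | intermediate
20 | 4-methoxybenzoyl chloride | COc1ccc(C(Cl)=O)cc1 | starting material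
21 | (3R,3aR,4S,8aR)-3-hydroxy-6,8a-dimethyl-3-(propan-2-yl)-1,2,3,3a,4,5,8,8a-octahydroazulen-4-yl 4-methoxybenzoate | COc1ccc(C(=O)O[C@H]2CC(C)=CC[C@@]3(C)CC[C@@](O)(C(C)C)[C@@H]23)cc1 | intermediate
22 | tert-butyl hydroperoxide | CC(C)(C)OO | starting material
23 | (3R,3aR,4S,8aS)-3-hydroxy-6,8a-dimethyl-8-oxo-3-(propan-2-yl)-1,2,3,3a,4,5,8,8a-octahydroazulen-4-yl 4-methoxybenzoate | COc1ccc(C(=O)O[C@H]2CC(C)=CC(=O)[C@@]3(C)CC[C@@](O)(C(C)C)[C@@H]23)cc1 | target

Total steps: 12. Longest linear sequence: 12 steps (1 to 23).

Steps most likely to fail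

Step 9 (Proposed new method). The ketyl may be reduced further or protonated before it adds, the O–S bond of the enol triflate may be cleaved reductively, or the samarium aldolate may reopen by retro-aldol reaction and scramble C3. The fallback sets out from 17 and comes back at 18, using known reactions only. Palladium-catalysed sulfination of the enol triflate (PhSO2Na, Pd2(dba)3, Xantphos, Cs2CO3, toluene, 80 °C) should give vinyl sulfone F1, a classical ketyl acceptor. SmI2/HMPA/t-BuOH then closes the five-membered ring by ketyl–olefin cyclization onto the α,β-unsaturated sulfone and should give hydroxy sulfone F2 with the same cis fusion and anti configuration at C3. Double deprotonation (LDA, 2.2 equiv, −78 °C) and oxidation of the α-sulfonyl carbanion with bis(trimethylsilyl) peroxide (oxidative desulfonylation) should give 18.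

Step 5. The copper catalyst may discriminate poorly between the faces of the flexible seven-membered enone, or the basic Grignard reagent may move the skipped double bond of 8 into conjugation before it adds. The fallback sets out from 8 and comes back at 16; it uses a non-basic nucleophile and builds the side chain in another way. Commercial 4-methylpent-1-en-3-ol is silylated with 2 (imidazole, DMF) to silyl ether F3, and hydrozirconation (Cp2ZrHCl, CH2Cl2) gives alkylzirconocene F4. Its copper-catalysed asymmetric conjugate addition to 8 (CuCl, AgNTf2, chiral phosphoramidite, Me3SiCl, Et2O, rt), a reaction type known to build quaternary centres on seven-membered enones, should give trimethylsilyl enol ether F5. MeLi followed by PhNTf2 should give silyloxy enol triflate F6, and Bu4NF removes the silyl ether to give 16.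

Step 12. Hydrogen abstraction may occur at the other allylic methylene or at the allylic methyl group, or the product may be oxidised further. The fallback sets out from 21 and comes back at 23 by a stepwise oxygen transposition. Epoxidation of the only alkene (mCPBA, NaHCO3, CH2Cl2) should give epoxide F7, whose facial mixture is of no consequence. Ring opening at the secondary carbon C7 with PhSeNa (from PhSeSePh and NaBH4, EtOH) should give hydroxy selenide F8. Oxidation with H2O2 and selenoxide syn-elimination, which can only go toward C8, should give tertiary allylic alcohol F9. Pyridinium chlorochromate then effects the oxidative 1,3-transposition (Babler–Dauben oxidation) to enone 23.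

Further compounds
F1 | step 9 | 4-methyl-1-[(1R)-1,4-dimethyl-6-(phenylsulfonyl)cyclohepta-3,6-dien-1-yl]pentan-3-one | CC(C)C(=O)CC[C@]1(C)CC=C(C)CC(S(=O)(=O)c2ccccc2)=C1
F2 | step 9 | (3R,3aS,8aR)-6,8a-dimethyl-4-(phenylsulfonyl)-3-(propan-2-yl)-1,2,3,3a,4,5,8,8a-octahydroazulen-3-ol, epimers at C4 | O=S(=O)(c3ccccc3)C1CC(C)=CC[C@@]2(C)CC[C@@](O)(C(C)C)[C@@H]12
F3 | step 5 | racemic tert-butyldimethyl[(4-methylpent-1-en-3-yl)oxy]silane | C=CC(O[Si](C)(C)C(C)(C)C)C(C)C
F4 | step 5 | chlorobis(cyclopentadienyl)[3-(tert-butyldimethylsilyloxy)-4-methylpentyl]zirconium | CC(C)C(O[Si](C)(C)C(C)(C)C)CC[Zr](Cl)(C1C=CC=C1)C1C=CC=C1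
F5 | step 5 | {[(3R)-3-[3-(tert-butyldimethylsilyloxy)-4-methylpentyl]-3,6-dimethylcyclohepta-1,5-dien-1-yl]oxy}trimethylsilane | C[Si](C)(C)OC1=C[C@](C)(CCC(O[Si](C)(C)C(C)(C)C)C(C)C)CC=C(C)C1
F6 | step 5 | (3R)-3-[3-(tert-butyldimethylsilyloxy)-4-methylpentyl]-3,6-dimethylcyclohepta-1,5-dien-1-yl trifluoromethanesulfonate | CC(C)C(O[Si](C)(C)C(C)(C)C)CC[C@]1(C)CC=C(C)CC(OS(=O)(=O)C(F)(F)F)=C1
F7 | step 12 | 6,7-epoxide of 21, both faces | COc1ccc(C(=O)O[C@H]2CC5(C)OC5C[C@@]3(C)CC[C@@](O)(C(C)C)[C@@H]23)cc1
F8 | step 12 | 6-hydroxy-7-(phenylselanyl) derivative of 21, saturated at C6–C7 | COc1ccc(C(=O)O[C@H]2CC(C)(O)C([Se]c5ccccc5)C[C@@]3(C)CC[C@@](O)(C(C)C)[C@@H]23)cc1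
F9 | step 12 | 6-hydroxy analogue of 21 with the double bond at C7=C8, epimers at C6 | COc1ccc(C(=O)O[C@H]2CC(C)(O)C=C[C@@]3(C)CC[C@@](O)(C(C)C)[C@@H]23)cc1
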